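(The readings are calculated on assumed constants.)

**Constants first.** I held no rate constant for this flask, so I made a constant from the two earlier runs.

| flask | substrate | gas phase | remark | time |
|---|---|---|---|---|
| theta | 0.050 M | 4.3 mM (held) | run made earlier |  |
| alpha | 0.20 M | 4.3 mM (held) | run made earlier |  |
| flask | 0.10 M | 4.3 mM (held) |  | 3.0 d |

| run | time / h | target / % |
|---|---|---|
| theta | 5.00 | 9.4 |
| theta | 15.0 | 23.9 |
| theta | 30.0 | 36.8 |
| theta | 40.0 | 41.7 |
| alpha | 10.0 | 10.3 |
| alpha | 20.0 | 16.1 |
| alpha | 30.0 | 21.7 |
| alpha | 40.0 | 24.1 |

(scatter of a reading: 0.5 percentage points)

- target at 3.0 d, in percent of the substrate charged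
- concentration of dissolved gas in solution at 3.0 d, in percent of saturation

- at the start none of the gas phase is in solution

**Charge exponent.** The last readings of theta and alpha give 0.396: the charge exponent, the log-log slope by which percent target at a fixed time falls with c(substrate). Going from theta's charge to the flask's multiplies percent target by 0.760.

**Hand chain.** Theta's last reading, so scaled, put the flask at 31.7% after 40.0 h. Running theta straight on at its last hourly gain until 3.0 d, then scaling, gave 43.6%.

**Weak link.** That straight line was the weak link, since theta's hourly gain shrank between its last two intervals, with a decay time of 22.2 h. With the gain dying away on that time, I estimated theta at 48.3%, and I committed to 36.7% for the flask. I reckoned no figure for the dissolved gas.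

**The result.** The forecast gave 40%, higher than my figure, and 98%, holding that “Late in the run consumption is tiny”. The flask gave 36.7% of target, with dissolved gas at 88.7% of saturation.

    gas phase ⇌ dissolved gas, rate k1*(csat - [dissolved gas]) (kL = 3.87 × 10⁻⁴ /s)
    substrate + dissolved gas → target (k = 0.00202 /M/s)
    dissolved gas + target → over-reacted product (k = 6.19 × 10⁻⁴ /M/s)
    substrate + target → side product (k = 6.60 × 10⁻⁵ /M/s)
    substrate ⇌ dormant form (K = 0.236, k = 1.94 × 10⁻⁵ /s)

**Two errors.** Theta's charge at 3.0 d actually holds 44.4%, less than my extension. Scaled by the exponent, that gives 33.7%, below the flask's 36.7%, so my close figure rested on two opposite errors. The flask held 36.7% of target at 3.0 d in part because dormant form falls back to substrate, without which it holds 12.9%, and because it was read then and not ten times later, when it holds 0.114%.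

**Second flask.** For the neighbour at 0.060 M, the exponent raises the flask's result to 44.9%; computed, it gives 42.7%.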